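**Plan**

- Ring atoms are numbered O1–O2–C3–C4–C5–C6 (C3 carries CH(CH3)CO2Me). C6 is a fully substituted carbon bound to peroxide oxygen O1 and carries CH3 plus the C16 triene chain, so it is the masked carbonyl carbon of (5E,9E)-farnesylacetone; O1–O2–C3–C4–C5 is an allylic hydroperoxide with a C4=C5 vinyl group. This pairing allows a peroxycarbenium/alkene ring closure.
- Cuts, in retrosynthetic order: C4–H (from a C4–Br helper); ring bond C5–C6; ketal bond C6–O1 (chain ketal + hydroperoxide); C3–O2 (SN2); C1 ester (from a vinyl group); C2–C3 (crotylboration).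
- Forward: crotylboration, sulfonate, peroxide SN2, ozonolysis to the ester, alkyne semihydrogenation, peroxyketal exchange with the chain ketone, closure of the only ring (the 1,2-dioxane) through C5–C6, removal of bromine.
- Stereochemistry: C2/C3 from reagent-controlled anti crotylboration followed by SN2 inversion at C3; C6 from the chair transition state of the ring closure, relayed from C3; both E alkenes arrive with farnesylacetone.

Key step: step 9

Assumption: (5E,9E)-farnesylacetone 12 is taken as available isomerically pure; bromide 17 is carried as a mixture at C4, since that carbon becomes CH2 in step 10.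

**Route**

Step 1
Reactants: 1 2,3-dimethylbut-2-ene
Product: 2 2-hydroperoxy-2-methoxypropane
Conditions: O3, MeOH/CH2Cl2, −78 °C; N2 purge; kept and used as a titrated solution
Reagents that add atoms: ozone [O-][O+]=O; methanol CO
Why: Criegee ozonolysis of a tetrasubstituted alkene in methanol traps the carbonyl oxide as the α-methoxy hydroperoxide; no stereocenter is formed.

Step 2
Reactants: 3 3-(trimethylsilyl)prop-2-ynal
Product: 5 (3S,4S)-4-methyl-1-(trimethylsilyl)hex-5-en-1-yn-3-ol, via borinate ester 4 (not isolated)
Conditions: trans-2-butene, KOtBu, n-BuLi, THF, −78 to −45 °C; (−)-Ipc2BOMe, −78 °C; BF3·OEt2; then 3, −78 °C; NaBO3·4H2O, THF/H2O, rt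
Reagents that add atoms: trans-2-butene C/C=C/C
Why: Brown crotylboration through a Zimmerman–Traxler chair: the E-crotyl geometry should give the anti (3,4) pair, and the isopinocampheyl groups derived from (+)-α-pinene should direct attack to the Si face of the aldehyde, giving (3S,4S).

Step 3
Reactants: 5 (3S,4S)-4-methyl-1-(trimethylsilyl)hex-5-en-1-yn-3-ol
Product: 6 (3S,4S)-4-methyl-1-(trimethylsilyl)hex-5-en-1-yn-3-yl methanesulfonate
Conditions: MsCl, Et3N, CH2Cl2, −20 °C; used without chromatography
Reagents that add atoms: methanesulfonyl chloride CS(=O)(=O)Cl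
Why: O-sulfonylation of a secondary propargylic alcohol breaks no bond at a stereocenter.

Step 4
Reactants: 6 (3S,4S)-4-methyl-1-(trimethylsilyl)hex-5-en-1-yn-3-yl methanesulfonate; 2 2-hydroperoxy-2-methoxypropane
Product: 8 (3R,4S)-3-[(2-methoxypropan-2-yl)peroxy]-4-methylhex-5-en-1-yne, via silylalkyne peroxide 7 (not isolated)
Conditions: 2 (1.5 equiv), CsOH·H2O (1.2 equiv), DMF, 0 °C; then K2CO3, MeOH, rt
Reagents that add atoms: none
Why: SN2 displacement of the activated propargylic methanesulfonate by the α-effect caesium peroxide should invert C3 (S to R) and leave C4 untouched; methanolic carbonate then cleaves the alkynyl C–Si bond.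

Step 5
Reactants: 8 (3R,4S)-3-[(2-methoxypropan-2-yl)peroxy]-4-methylhex-5-en-1-yne
Product: 10 methyl (2R,3R)-3-[(2-methoxypropan-2-yl)peroxy]-2-methylpent-4-ynoate, via methoxy hydroperoxide 9 (not isolated)
Conditions: O3 (one equivalent, dye end-point), CH2Cl2/MeOH 4:1, NaHCO3, −78 °C; then Ac2O, Et3N, CH2Cl2, 0 °C to rt
Reagents that add atoms: ozone [O-][O+]=O; methanol CO
Why: Criegee ozonolysis of the monosubstituted alkene (much more reactive to ozone than the alkyne) in methanol gives α-methoxy hydroperoxide 9, whose peracetate fragments under Et3N to the methyl ester; the ester level is reached without an epimerisable β-peroxy aldehyde, and the descriptors change only through new CIP ranks.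

Step 6
Reactants: 10 methyl (2R,3R)-3-[(2-methoxypropan-2-yl)peroxy]-2-methylpent-4-ynoate
Product: 11 methyl (2R,3S)-3-[(2-methoxypropan-2-yl)peroxy]-2-methylpent-4-enoate
Conditions: H2 (1 atm, stopped after one equivalent), Pd/CaCO3 poisoned with Pb(OAc)2 (Lindlar catalyst), quinoline, EtOAc, 0 °C
Reagents that add atoms: none
Why: Lindlar semihydrogenation: the terminal alkyne should bind and reduce on the poisoned palladium faster than the product alkene or the O–O bond; no stereocenter is involved.

Step 7
Reactants: 12 (5E,9E)-6,10,14-trimethylpentadeca-5,9,13-trien-2-one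
Product: 13 (5E,9E)-2,2-dimethoxy-6,10,14-trimethylpentadeca-5,9,13-triene
Conditions: HC(OMe)3, MeOH, pyridinium p-toluenesulfonate (cat.), rt; Et3N quench
Reagents that add atoms: trimethyl orthoformate COC(OC)OC
Why: Acid-catalysed ketalisation driven by the orthoformate as water scavenger; the weak acid should leave the trisubstituted alkenes and their E geometry untouched.

Step 8
Reactants: 11 methyl (2R,3S)-3-[(2-methoxypropan-2-yl)peroxy]-2-methylpent-4-enoate; 13 (5E,9E)-2,2-dimethoxy-6,10,14-trimethylpentadeca-5,9,13-triene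
Product: 15 methyl (2R,3S)-3-{[(5E,9E)-2-methoxy-6,10,14-trimethylpentadeca-5,9,13-trien-2-yl]peroxy}-2-methylpent-4-enoate (both epimers at the ketal carbon), via hydroperoxide 14 (not isolated)
Conditions: AcOH/THF/H2O 4:2:1, rt; extraction into CH2Cl2 with BHT, not taken to dryness; then 13 (1.5 equiv), pyridinium p-toluenesulfonate (cat.), 4 Å molecular sieves, CH2Cl2, 0 °C to rt; Et3N
Reagents that add atoms: none
Why: Mild aqueous acid hydrolyses the acetone-derived monoperoxyketal (a ketal-type protecting group for hydroperoxides), and the free hydroperoxide then exchanges into the oxocarbenium ion from 13 (transketalisation); the new ketal centre is lost again in step 9.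

Step 9
Reactants: 15 methyl (2R,3S)-3-{[(5E,9E)-2-methoxy-6,10,14-trimethylpentadeca-5,9,13-trien-2-yl]peroxy}-2-methylpent-4-enoate
Product: 17 methyl (2R)-2-[(3R,6R)-4-bromo-6-methyl-6-[(3E,7E)-4,8,12-trimethyltrideca-3,7,11-trien-1-yl]-1,2-dioxan-3-yl]propanoate (C4 epimers; C3 has the same spatial arrangement as in the target, its descriptor changes because Br raises the rank of C4), via peroxycarbenium ion 16 (not isolated)
Conditions: SnBr4 (1.2 equiv), 2,6-di-tert-butyl-4-methylpyridine (0.3 equiv), CH2Cl2 (0.01 M), −78 °C; Et3N/MeOH then NaHCO3 quench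
Reagents that add atoms: tin tetrabromide Br[Sn](Br)(Br)Br
Why: SnBr4 abstracts methoxide from either ketal epimer of 15 (stereoconvergent) to give the planar peroxycarbenium ion 16; its cationic carbon (future C6) is attacked by the terminal carbon of the tethered vinyl group (future C5) in a 6-endo-trig closure that forms C5–C6 and leaves a secondary cation at C4, which bromide captures. The closest known reaction type is the Lewis acid-mediated cyclisation of unsaturated monoperoxyketals through peroxycarbenium ions, the peroxide counterpart of the halo-Prins cyclisation. The one ring formed, the 1,2-dioxane, closes through a chair with the CH(CH3)CO2Me group on C3 equatorial, and C3 keeps its configuration because the oxonia-Cope pathway that scrambles ordinary Prins substrates would here require an O=O+ fragment. C6 is set by the geometry of 16: the long chain prefers to lie anti to the O–O bond and becomes equatorial, while the methyl group syn to O–O becomes axial and cis to the C3 side chain, which is the (6R) arrangement of the target; C4–Br forms as an inconsequential mixture. The step needs (a) 6-endo rather than 5-exo closure, secured by secondary versus primary cation stability, (b) attack by the vinyl group rather than by the three trisubstituted chain alkenes, secured by the six-membered transition state (the chain alkenes can only close four-membered, five-endo or eight-membered and larger rings) and by high dilution, and (c) discrimination of methyl from the chain at C6, which rests on the modest geometric bias of 16 and is the weakest element.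

Step 10
Reactants: 17 methyl (2R)-2-[(3R,6R)-4-bromo-6-methyl-6-[(3E,7E)-4,8,12-trimethyltrideca-3,7,11-trien-1-yl]-1,2-dioxan-3-yl]propanoate
Product: 18 methyl (2R)-2-[(3S,6R)-6-methyl-6-[(3E,7E)-4,8,12-trimethyltrideca-3,7,11-trien-1-yl]-1,2-dioxan-3-yl]propanoate
Conditions: Bu3SnH (2 equiv, 0.3 M), Et3B (0.2 equiv), trace air, toluene, 0 °C to rt
Reagents that add atoms: none
Why: Radical-chain dehalogenation: Bu3Sn• should abstract bromine much faster than it attacks the dialkyl peroxide, and the secondary C4 radical is quenched by Sn–H at high hydride concentration before β-scission or cyclisation, so C4 becomes CH2 without touching C2, C3 or C6.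

**Compound list**

1 | 2,3-dimethylbut-2-ene | CC(C)=C(C)C | starting material
2 | 2-hydroperoxy-2-methoxypropane | COC(C)(C)OO | intermediate
3 | 3-(trimethylsilyl)prop-2-ynal | C[Si](C)(C)C#CC=O | starting material
4 | (3S,4S)-4-methyl-1-(trimethylsilyl)hex-5-en-1-yn-3-yl diisopinocampheylborinate (Ipc groups from (+)-α-pinene) | C=C[C@H](C)[C@H](OB([C@H]1[C@H](C)[C@H]2C[C@@H](C1)C2(C)C)[C@H]1[C@H](C)[C@H]2C[C@@H](C1)C2(C)C)C#C[Si](C)(C)C | intermediate
5 | (3S,4S)-4-methyl-1-(trimethylsilyl)hex-5-en-1-yn-3-ol | C=C[C@H](C)[C@H](O)C#C[Si](C)(C)C | intermediate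
6 | (3S,4S)-4-methyl-1-(trimethylsilyl)hex-5-en-1-yn-3-yl methanesulfonate | C=C[C@H](C)[C@H](OS(C)(=O)=O)C#C[Si](C)(C)C | intermediate
7 | trimethyl[(3R,4S)-3-[(2-methoxypropan-2-yl)peroxy]-4-methylhex-5-en-1-yn-1-yl]silane | C=C[C@H](C)[C@@H](OOC(C)(C)OC)C#C[Si](C)(C)C | intermediate
8 | (3R,4S)-3-[(2-methoxypropan-2-yl)peroxy]-4-methylhex-5-en-1-yne | C=C[C@H](C)[C@@H](OOC(C)(C)OC)C#C | intermediate
9 | (2R,3R)-1-hydroperoxy-1-methoxy-3-[(2-methoxypropan-2-yl)peroxy]-2-methylpent-4-yne (C1 epimers) | COC(OO)[C@H](C)[C@@H](OOC(C)(C)OC)C#C | intermediate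
10 | methyl (2R,3R)-3-[(2-methoxypropan-2-yl)peroxy]-2-methylpent-4-ynoate | COC(=O)[C@H](C)[C@@H](OOC(C)(C)OC)C#C | intermediate
11 | methyl (2R,3S)-3-[(2-methoxypropan-2-yl)peroxy]-2-methylpent-4-enoate | COC(=O)[C@H](C)[C@@H](OOC(C)(C)OC)C=C | intermediate
12 | (5E,9E)-6,10,14-trimethylpentadeca-5,9,13-trien-2-one (farnesylacetone) | CC(=O)CC/C=C(\C)CC/C=C(\C)CCC=C(C)C | starting material
13 | (5E,9E)-2,2-dimethoxy-6,10,14-trimethylpentadeca-5,9,13-triene | COC(C)(OC)CC/C=C(\C)CC/C=C(\C)CCC=C(C)C | intermediate
14 | methyl (2R,3S)-3-hydroperoxy-2-methylpent-4-enoate | COC(=O)[C@H](C)[C@@H](OO)C=C | intermediate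
15 | methyl (2R,3S)-3-{[(5E,9E)-2-methoxy-6,10,14-trimethylpentadeca-5,9,13-trien-2-yl]peroxy}-2-methylpent-4-enoate | COC(=O)[C@H](C)[C@@H](OOC(C)(OC)CC/C=C(\C)CC/C=C(\C)CCC=C(C)C)C=C | intermediate
16 | peroxycarbenium ion from 15 (methoxide removed), as its tetrabromo(methoxy)stannate ion pair | COC(=O)[C@H](C)[C@@H](O[O+]=C(C)CC/C=C(\C)CC/C=C(\C)CCC=C(C)C)C=C.CO[Sn-](Br)(Br)(Br)Br | intermediate
17 | methyl (2R)-2-[(3R,6R)-4-bromo-6-methyl-6-[(3E,7E)-4,8,12-trimethyltrideca-3,7,11-trien-1-yl]-1,2-dioxan-3-yl]propanoate (C4 epimers) | COC(=O)[C@H](C)[C@@H]1C(Br)C[C@@](C)(CC/C=C(\C)CC/C=C(\C)CCC=C(C)C)OO1 | intermediate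
18 | methyl (2R)-2-[(3S,6R)-6-methyl-6-[(3E,7E)-4,8,12-trimethyltrideca-3,7,11-trien-1-yl]-1,2-dioxan-3-yl]propanoate | COC(=O)[C@H](C)[C@@H]1CC[C@@](C)(CC/C=C(\C)CC/C=C(\C)CCC=C(C)C)OO1 | target

**Totals**

Total step count: 10. Longest linear sequence: 8 steps (steps 2–6 and 8–10, from 3).

**Steps most likely to fail**

1. Step 9. Facial selectivity at C6 may erode because methyl and the CH2 chain differ little in size. The secondary C4 cation may also be diverted before bromide reaches it: capture by the ester carbonyl to a lactone, a 1,2-hydride shift from C3, or capture of ion 16 by a chain alkene.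
Fallback (sets out from 6, returns at 18): the cation is terminated by silicon instead of bromide, so that no free secondary cation and no radical step are needed. Step 4 is run without the methanolic carbonate stage, so that silylalkyne peroxide 7 is isolated. Ozonolysis in CH2Cl2/MeOH gives the silylated α-methoxy hydroperoxide F1, and Ac2O/Et3N converts it into the silylalkynyl ester F2. Semihydrogenation (H2, Pd/CaCO3 poisoned with Pb(OAc)2, quinoline) gives the (Z)-vinylsilane ester F3. AcOH/THF/H2O releases the vinylsilane hydroperoxide F4, which with 13 and pyridinium p-toluenesulfonate gives the vinylsilane peroxyketal F5. SnCl4 in CH2Cl2 at −78 °C ionises F5 to the silylated peroxycarbenium ion F6. Attack through the silicon-bearing carbon gives a β-silyl-stabilised C4 cation that collapses by loss of the silyl group to the 3,6-dihydro-1,2-dioxin F7 (vinylsilane-terminated cation cyclisation; the Z geometry is the one required for an endocyclic closure). Diimide (dipotassium azodicarboxylate, AcOH, MeOH, 0 °C) should then reduce the cis-disubstituted ring alkene in preference to the trisubstituted chain alkenes and give 18. This fallback addresses cation diversion; it does not improve the methyl/chain discrimination at C6.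

2. Step 6. Hydrogenolysis of the O–O bond, or over-reduction of the vinyl group to ethyl, may compete on the palladium surface.
Fallback (sets out from 10, returns at 11): hydrometallation–protonolysis replaces heterogeneous hydrogenation. syn-Hydrozirconation with Cp2Zr(H)Cl (1.1 equiv, CH2Cl2, 0 °C) should add to the terminal alkyne much faster than it reduces the ester and gives the alkenylzirconocene F8; protonolysis with water gives 11. This sequence cannot over-reduce.

3. Step 4. E2 loss of methanesulfonate toward the allylic C4–H (giving a dienyne) or SN2′ attack (giving an allenyl peroxide) may compete with direct substitution at the hindered propargylic carbon.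
Fallback (sets out from 6, returns at 8): free hydrogen peroxide is used as the nucleophile and the protecting group is added afterwards. Perhydrolysis (50% H2O2 in large excess, KOH, MeOH, 0 °C) uses a small nucleophile buffered by the excess peroxide, cleaves the silyl group in the same medium and gives the free propargylic hydroperoxide F9 with inversion. Capping with 2-methoxypropene and pyridinium p-toluenesulfonate in CH2Cl2 gives 8.

Further compounds
F1 | step 9 | (2R,3R)-1-hydroperoxy-1-methoxy-3-[(2-methoxypropan-2-yl)peroxy]-2-methyl-5-(trimethylsilyl)pent-4-yne (C1 epimers) | COC(OO)[C@H](C)[C@@H](OOC(C)(C)OC)C#C[Si](C)(C)C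
F2 | step 9 | methyl (2R,3R)-3-[(2-methoxypropan-2-yl)peroxy]-2-methyl-5-(trimethylsilyl)pent-4-ynoate | COC(=O)[C@H](C)[C@@H](OOC(C)(C)OC)C#C[Si](C)(C)C
F3 | step 9 | methyl (2R,3R,4Z)-3-[(2-methoxypropan-2-yl)peroxy]-2-methyl-5-(trimethylsilyl)pent-4-enoate | COC(=O)[C@H](C)[C@@H](OOC(C)(C)OC)/C=C\[Si](C)(C)C
F4 | step 9 | methyl (2R,3R,4Z)-3-hydroperoxy-2-methyl-5-(trimethylsilyl)pent-4-enoate | COC(=O)[C@H](C)[C@@H](OO)/C=C\[Si](C)(C)C
F5 | step 9 | methyl (2R,3R,4Z)-3-{[(5E,9E)-2-methoxy-6,10,14-trimethylpentadeca-5,9,13-trien-2-yl]peroxy}-2-methyl-5-(trimethylsilyl)pent-4-enoate | COC(=O)[C@H](C)[C@@H](OOC(C)(OC)CC/C=C(\C)CC/C=C(\C)CCC=C(C)C)/C=C\[Si](C)(C)C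
F6 | step 9 | peroxycarbenium ion from F5 (methoxide removed), as its tetrachloro(methoxy)stannate ion pair | COC(=O)[C@H](C)[C@@H](O[O+]=C(C)CC/C=C(\C)CC/C=C(\C)CCC=C(C)C)/C=C\[Si](C)(C)C.CO[Sn-](Cl)(Cl)(Cl)Cl
F7 | step 9 | methyl (2R)-2-[(3S,6R)-6-methyl-6-[(3E,7E)-4,8,12-trimethyltrideca-3,7,11-trien-1-yl]-3,6-dihydro-1,2-dioxin-3-yl]propanoate | COC(=O)[C@H](C)[C@@H]1C=C[C@@](C)(CC/C=C(\C)CC/C=C(\C)CCC=C(C)C)OO1
F8 | step 6 | methyl (2R,3R,4E)-5-[chlorobis(cyclopentadienyl)zirconio]-3-[(2-methoxypropan-2-yl)peroxy]-2-methylpent-4-enoate | COC(=O)[C@H](C)[C@@H](OOC(C)(C)OC)/C=C/[Zr](Cl)(C1C=CC=C1)C1C=CC=C1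
F9 | step 4 | (3R,4S)-3-hydroperoxy-4-methylhex-5-en-1-yne | C=C[C@H](C)[C@@H](OO)C#C
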